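**Plan**

- Numbering: C1 (alkyne CH) to C15 (CH3) along the chain. Ring A is the enol-ether ring (O, C7–C10), ring B the other ring (O, C9–C12), and C9–C10 is the fusion bond.
- Retrosynthetic cuts: C8–Br (from the C8 alcohol); C3=C4 and C5–C6 (side chain); O–C7 of ring A (alkyne iodoetherification); C7–C8 (acetylide on a lactone carbonyl). Ring B is then traced back to a six-membered lactone O(C12)–C8(=O)–C9=C10–C11–C12, whose C9=C10 bond is cut (intramolecular Wittig), with C8 and C9 coming from Ph3P=C=C=O.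
- Forward order: bromohydrin aldehyde, then the δ-lactone (C9–C10 made, ring closed), then the epoxy lactone, then ring B by moving the C12 oxygen from C8 to C9, then ring A, then the side chain, then the C8 bromide.
- Feature used: the C12 oxygen is β to C10, and C8, next to C9, carries a heteroatom. C8 can therefore serve as the carbonyl of a temporary lactone that ties O(C12) to C9; the six-membered ring allows only the Z olefin and lets C12 control C9 and C10.
- Stereochemistry: C12 and C13 come from one catalytic Shi epoxidation (C13 inverted by bromide). C10 and C9 are relayed from C12 (trans epoxidation of the lactone, SN2 inversion at C9). C8 comes from a C10–OH-directed reduction, then inversion to the bromide. The E enol ether comes from anti iodoetherification plus a retentive coupling, the Z enyne from a Peterson olefination.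

Key step: step 4

**Step 1**
Reactants: 1 (E)-hex-3-en-1-ol
Product: 2 2-[(2R,3R)-3-ethyloxiran-2-yl]ethan-1-ol
Conditions: D-fructose-derived Shi ketone (0.3 equiv), Oxone (2KHSO5·KHSO4·K2SO4), K2CO3, Bu4NHSO4 (cat.), MeCN–dimethoxymethane/aq. buffer (pH about 10.5), 0 °C
Reagents that add atoms: Oxone (active part potassium peroxymonosulfate), [K+].[O-]S(=O)(=O)OO
Why: Shi asymmetric epoxidation, in which the chiral dioxirane should attack the trans olefin through the spiro transition state from one face and set C12 and C13 as the (R,R)-epoxide, the free homoallylic hydroxyl being tolerated at the buffered pH.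

**Step 2**
Reactants: 2 2-[(2R,3R)-3-ethyloxiran-2-yl]ethan-1-ol
Product: 3 (3R,4S)-4-bromohexane-1,3-diol
Conditions: MgBr2·OEt2, Et2O, −20 → 0 °C; aqueous work-up
Reagents that add atoms: magnesium bromide diethyl etherate, [Mg+2].[Br-].[Br-].CCOCC
Why: Chelation-directed SN2 opening of a 3,4-epoxy alcohol, in which Mg2+ should bridge the hydroxyl and the oxirane oxygen so that bromide attacks C13 (outside the chelate and farther from the hydroxyl) with inversion, giving the anti bromohydrin and leaving C12 untouched; attack at C12 or tetrahydrofuran formation by the hydroxyl are the side paths to watch.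

**Step 3**
Reactants: 3 (3R,4S)-4-bromohexane-1,3-diol
Product: 4 (3R,4S)-4-bromo-3-hydroxyhexanal
Conditions: TEMPO (0.1 equiv), PhI(OAc)2 (1.1 equiv), CH2Cl2, rt; used crude
Reagents that add atoms: none
Why: Oxoammonium (TEMPO) oxidation is selective for the primary over the secondary alcohol and runs without base, so the bromohydrin should survive.

**Step 4**
Reactants: 4 (3R,4S)-4-bromo-3-hydroxyhexanal
Product: 6 (6R)-6-[(1S)-1-bromopropyl]-5,6-dihydro-2H-pyran-2-one, via ester ylide 5 (not isolated)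
Conditions: Ph3P=C=C=O (1.2 equiv), THF, 60 °C
Reagents that add atoms: (triphenylphosphoranylidene)ketene, O=C=C=P(c1ccccc1)(c1ccccc1)c1ccccc1
Why: The C12 hydroxyl adds across the C=C bond of the cumulated ylide to give ester ylide 5, whose ylide carbon (C9) then attacks the aldehyde carbon C10 in an intramolecular Wittig reaction that expels Ph3PO. The closest known reaction type is the domino addition–Wittig lactone annulation of hydroxy aldehydes and hydroxy ketones with this ylide. One ring is closed, the six-membered unsaturated lactone O–C8(=O)–C9=C10–C11–C12, by 6-exo-trig attack of the ylide carbon on the aldehyde and collapse of the oxaphosphetane. No stereocenter is formed, but the ring can hold only the Z olefin, and this geometry is what later lets C12 direct the new centers at C9 and C10. The step needs O-acylation before any olefination and no β-elimination of the aldol; the cumulated ylide should not olefinate an aldehyde until it has taken up the O–H group, and the neutral medium spares the β-hydroxy aldehyde and the bromohydrin.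

**Step 5**
Reactants: 6 (6R)-6-[(1S)-1-bromopropyl]-5,6-dihydro-2H-pyran-2-one
Product: 7 (1S,4R,6S)-4-[(1S)-1-bromopropyl]-3,7-dioxabicyclo[4.1.0]heptan-2-one
Conditions: TBHP (anhydrous), n-BuLi, THF, −78 → −20 °C; aqueous work-up
Reagents that add atoms: tert-butyl hydroperoxide, CC(C)(C)OO
Why: Weitz–Scheffer-type nucleophilic epoxidation, in which tert-butylperoxide should add to C10 anti to the C12 side chain of the half-chair lactone and the enolate then closes the oxirane, so that C10 (final) and C9 (to be inverted) are set trans to the C12 substituent.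

**Step 6**
Reactants: 7 (1S,4R,6S)-4-[(1S)-1-bromopropyl]-3,7-dioxabicyclo[4.1.0]heptan-2-one
Product: 9 1-[(2R,3S,5R)-5-[(1S)-1-bromopropyl]-3-hydroxyoxolan-2-yl]-3-(trimethylsilyl)prop-2-yn-1-one, via lactol 8 (not isolated)
Conditions: i) TMSC≡CH, n-BuLi, THF, −78 °C, then 7 (1.1 equiv acetylide), −78 °C, AcOH quench at −78 °C; ii) crude 8, Mg(ClO4)2 (0.3 equiv), MeCN, 0 °C → rt
Reagents that add atoms: (trimethylsilyl)acetylene (as its lithium salt), C#C[Si](C)(C)C
Why: Proposed new method: 1,2-addition of the acetylide to the lactone carbonyl gives lactol 8, which is in ring–chain equilibrium with the δ-hydroxy α,β-epoxy ynone; with Mg2+ held between the ynone carbonyl and the oxirane oxygen, the C12 hydroxyl should open the epoxide at C9 by SN2 attack with inversion (a five-membered ring, whereas attack at C10 would need an oxetane), which moves the C12 oxygen from C8 to C9, contracts the six-membered ring to ring B and frees the C10 hydroxyl cis to the acyl group and trans to the C12 side chain; the closest known reaction types are the base-induced contraction of α-sulfonyloxy δ-lactones to tetrahydrofuran-2-carboxylates and the α-selective opening of α,β-epoxy ketones by heteroatom nucleophiles, and non-basic conditions are chosen so that no C12 alkoxide can displace the C13 bromide.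

**Step 7**
Reactants: 9 1-[(2R,3S,5R)-5-[(1S)-1-bromopropyl]-3-hydroxyoxolan-2-yl]-3-(trimethylsilyl)prop-2-yn-1-one
Product: 10 (1S)-1-[(2R,3S,5R)-5-[(1S)-1-bromopropyl]-3-hydroxyoxolan-2-yl]-3-(trimethylsilyl)prop-2-yn-1-ol
Conditions: Me4NBH(OAc)3, MeCN–AcOH (1:1), −30 °C
Reagents that add atoms: none
Why: Evans–Saksena reduction, in which the C10 hydroxyl binds the acetoxyborohydride and delivers hydride within a chair transition state, which should give the 1,3-anti diol and so set C8 as the (S)-carbinol.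

**Step 8**
Reactants: 10 (1S)-1-[(2R,3S,5R)-5-[(1S)-1-bromopropyl]-3-hydroxyoxolan-2-yl]-3-(trimethylsilyl)prop-2-yn-1-ol
Product: 11 (1S)-1-[(2R,3S,5R)-5-[(1S)-1-bromopropyl]-3-hydroxyoxolan-2-yl]prop-2-yn-1-ol
Conditions: K2CO3 (0.2 equiv), MeOH, 0 °C → rt
Reagents that add atoms: none
Why: Base-catalysed methanolysis of the alkynyl C–Si bond; the bromide has no neighbouring free hydroxyl at this stage and the diol is untouched.

**Step 9**
Reactants: 11 (1S)-1-[(2R,3S,5R)-5-[(1S)-1-bromopropyl]-3-hydroxyoxolan-2-yl]prop-2-yn-1-ol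
Product: 12 (2E,3R,3aS,5R,6aS)-5-[(1S)-1-bromopropyl]-2-(iodomethylidene)hexahydrofuro[3,2-b]furan-3-ol
Conditions: I2, NaHCO3, MeCN, 0 °C
Reagents that add atoms: iodine, II
Why: 5-exo-dig iodoetherification, in which only the C10 hydroxyl can reach the activated alkyne and anti addition of oxygen and iodine across the triple bond should give cis-fused ring A with the (E)-iodomethylidene group (iodine trans to the ring oxygen).

**Step 10**
Reactants: 12 (2E,3R,3aS,5R,6aS)-5-[(1S)-1-bromopropyl]-2-(iodomethylidene)hexahydrofuro[3,2-b]furan-3-ol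
Product: 13 triethyl{[(2E,3R,3aR,5R,6aS)-5-[(1S)-1-bromopropyl]-2-(iodomethylidene)hexahydrofuro[3,2-b]furan-3-yl]oxy}silane
Conditions: Et3SiOTf, 2,6-lutidine, CH2Cl2, −78 °C
Reagents that add atoms: triethylsilyl triflate, CC[Si](CC)(CC)OS(=O)(=O)C(F)(F)F
Why: Silylation of the remaining allylic hydroxyl under lutidine buffering protects it from the organometallic steps and keeps the acid-sensitive enol ether intact.

**Step 11**
Reactants: 13 triethyl{[(2E,3R,3aR,5R,6aS)-5-[(1S)-1-bromopropyl]-2-(iodomethylidene)hexahydrofuro[3,2-b]furan-3-yl]oxy}silane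
Product: 14 ethyl (3E)-3-[(3R,3aR,5R,6aS)-5-[(1S)-1-bromopropyl]-3-[(triethylsilyl)oxy]hexahydrofuro[3,2-b]furan-2-ylidene]propanoate
Conditions: BrZnCH2CO2Et (3 equiv), Pd(PPh3)4 (5 mol%), THF, rt → 45 °C
Reagents that add atoms: Reformatsky reagent (2-ethoxy-2-oxoethyl)zinc bromide, CCOC(=O)C[Zn]Br
Why: Negishi-type cross-coupling of the Reformatsky reagent, in which oxidative addition of zerovalent palladium into the C–I bond and reductive elimination occur with retention, so C5 ends up trans to the ring oxygen; the secondary bromide and the allylic silyl ether should not react.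

**Step 12**
Reactants: 14 ethyl (3E)-3-[(3R,3aR,5R,6aS)-5-[(1S)-1-bromopropyl]-3-[(triethylsilyl)oxy]hexahydrofuro[3,2-b]furan-2-ylidene]propanoate
Product: 15 (3E)-3-[(3R,3aR,5R,6aS)-5-[(1S)-1-bromopropyl]-3-[(triethylsilyl)oxy]hexahydrofuro[3,2-b]furan-2-ylidene]propanal
Conditions: i-Bu2AlH (1.1 equiv), CH2Cl2, −78 °C; Rochelle-salt work-up; used at once
Reagents that add atoms: none
Why: Partial reduction of the ester at −78 °C stops at the aldehyde through the stable tetrahedral aluminium hemiacetal, and the β,γ-unsaturated aldehyde is not stored.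

**Step 13**
Reactants: 15 (3E)-3-[(3R,3aR,5R,6aS)-5-[(1S)-1-bromopropyl]-3-[(triethylsilyl)oxy]hexahydrofuro[3,2-b]furan-2-ylidene]propanal
Product: 16 triethyl{[(2E,3R,3aR,5R,6aS)-5-[(1S)-1-bromopropyl]-2-[(3Z)-6-[tri(propan-2-yl)silyl]hex-3-en-5-yn-1-ylidene]hexahydrofuro[3,2-b]furan-3-yl]oxy}silane
Conditions: 1,3-bis(triisopropylsilyl)propyne, n-BuLi, THF, −20 °C; then 15, −78 °C → rt
Reagents that add atoms: 1,3-bis(triisopropylsilyl)propyne, CC(C)[Si](C(C)C)(C(C)C)CC#C[Si](C(C)C)(C(C)C)C(C)C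
Why: Peterson olefination with the lithiated bis-silylpropyne, in which syn elimination of silanolate from the adduct favoured by the bulky silyl groups should give the Z enyne, and addition at −78 °C should outrun enolisation of the aldehyde.

**Step 14**
Reactants: 16 triethyl{[(2E,3R,3aR,5R,6aS)-5-[(1S)-1-bromopropyl]-2-[(3Z)-6-[tri(propan-2-yl)silyl]hex-3-en-5-yn-1-ylidene]hexahydrofuro[3,2-b]furan-3-yl]oxy}silane
Product: 17 (2E,3R,3aS,5R,6aS)-5-[(1S)-1-bromopropyl]-2-[(3Z)-hex-3-en-5-yn-1-ylidene]hexahydrofuro[3,2-b]furan-3-ol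
Conditions: Bu4NF (2.5 equiv), THF, 0 °C
Reagents that add atoms: none
Why: Fluoride cleaves both the O–Si bond of the triethylsilyl ether and the C(sp)–Si bond of the alkynylsilane, which frees the C8 alcohol and the terminal alkyne in one operation.

**Step 15**
Reactants: 17 (2E,3R,3aS,5R,6aS)-5-[(1S)-1-bromopropyl]-2-[(3Z)-hex-3-en-5-yn-1-ylidene]hexahydrofuro[3,2-b]furan-3-ol
Product: 18 (2E,3S,3aR,5R,6aS)-3-bromo-5-[(1S)-1-bromopropyl]-2-[(3Z)-hex-3-en-5-yn-1-ylidene]hexahydrofuro[3,2-b]furan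
Conditions: CBr4, PPh3, 2,6-di-tert-butyl-4-methylpyridine (0.2 equiv), CH2Cl2, 0 °C
Reagents that add atoms: carbon tetrabromide, BrC(Br)(Br)Br
Why: Appel reaction, in which the alkoxyphosphonium ion of the endo C8 alcohol is displaced by bromide in an SN2 step from the open convex face with inversion, giving the exo (8S) bromide, while the buffered non-acidic medium should leave the enol ether in place.

**Compound list**

1 | (E)-hex-3-en-1-ol | OCC/C=C/CC | starting material
2 | 2-[(2R,3R)-3-ethyloxiran-2-yl]ethan-1-ol | OCC[C@H]1O[C@@H]1CC | intermediate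
3 | (3R,4S)-4-bromohexane-1,3-diol | OCC[C@H]([C@@H](Br)CC)O | intermediate
4 | (3R,4S)-4-bromo-3-hydroxyhexanal | O=CC[C@H]([C@@H](Br)CC)O | intermediate
5 | (3R,4S)-4-bromo-1-oxohexan-3-yl (triphenyl-λ5-phosphanylidene)acetate (ester ylide) | O=CC[C@H]([C@@H](Br)CC)OC(=O)C=P(c1ccccc1)(c1ccccc1)c1ccccc1 | intermediate
6 | (6R)-6-[(1S)-1-bromopropyl]-5,6-dihydro-2H-pyran-2-one | O=C1C=CC[C@H]([C@@H](Br)CC)O1 | intermediate
7 | (1S,4R,6S)-4-[(1S)-1-bromopropyl]-3,7-dioxabicyclo[4.1.0]heptan-2-one | O=C1[C@H]2O[C@H]2C[C@H]([C@@H](Br)CC)O1 | intermediate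
8 | (1S,4R,6S)-4-[(1S)-1-bromopropyl]-2-[(trimethylsilyl)ethynyl]-3,7-dioxabicyclo[4.1.0]heptan-2-ol (lactol, both C2 epimers) | OC1(C#C[Si](C)(C)C)[C@H]2O[C@H]2C[C@H]([C@@H](Br)CC)O1 | intermediate
9 | 1-[(2R,3S,5R)-5-[(1S)-1-bromopropyl]-3-hydroxyoxolan-2-yl]-3-(trimethylsilyl)prop-2-yn-1-one | O[C@H]1C[C@H]([C@@H](Br)CC)O[C@H]1C(=O)C#C[Si](C)(C)C | intermediate
10 | (1S)-1-[(2R,3S,5R)-5-[(1S)-1-bromopropyl]-3-hydroxyoxolan-2-yl]-3-(trimethylsilyl)prop-2-yn-1-ol | O[C@H]1C[C@H]([C@@H](Br)CC)O[C@H]1[C@@H](O)C#C[Si](C)(C)C | intermediate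
11 | (1S)-1-[(2R,3S,5R)-5-[(1S)-1-bromopropyl]-3-hydroxyoxolan-2-yl]prop-2-yn-1-ol | O[C@H]1C[C@H]([C@@H](Br)CC)O[C@H]1[C@@H](O)C#C | intermediate
12 | (2E,3R,3aS,5R,6aS)-5-[(1S)-1-bromopropyl]-2-(iodomethylidene)hexahydrofuro[3,2-b]furan-3-ol | I/C=C1/O[C@H]2C[C@H]([C@@H](Br)CC)O[C@H]2[C@H]1O | intermediate
13 | triethyl{[(2E,3R,3aR,5R,6aS)-5-[(1S)-1-bromopropyl]-2-(iodomethylidene)hexahydrofuro[3,2-b]furan-3-yl]oxy}silane | I/C=C1/O[C@H]2C[C@H]([C@@H](Br)CC)O[C@H]2[C@H]1O[Si](CC)(CC)CC | intermediate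
14 | ethyl (3E)-3-[(3R,3aR,5R,6aS)-5-[(1S)-1-bromopropyl]-3-[(triethylsilyl)oxy]hexahydrofuro[3,2-b]furan-2-ylidene]propanoate | CCOC(=O)C/C=C1/O[C@H]2C[C@H]([C@@H](Br)CC)O[C@H]2[C@H]1O[Si](CC)(CC)CC | intermediate
15 | (3E)-3-[(3R,3aR,5R,6aS)-5-[(1S)-1-bromopropyl]-3-[(triethylsilyl)oxy]hexahydrofuro[3,2-b]furan-2-ylidene]propanal | O=CC/C=C1/O[C@H]2C[C@H]([C@@H](Br)CC)O[C@H]2[C@H]1O[Si](CC)(CC)CC | intermediate
16 | triethyl{[(2E,3R,3aR,5R,6aS)-5-[(1S)-1-bromopropyl]-2-[(3Z)-6-[tri(propan-2-yl)silyl]hex-3-en-5-yn-1-ylidene]hexahydrofuro[3,2-b]furan-3-yl]oxy}silane | CC(C)[Si](C(C)C)(C(C)C)C#C/C=C\C/C=C1/O[C@H]2C[C@H]([C@@H](Br)CC)O[C@H]2[C@H]1O[Si](CC)(CC)CC | intermediate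
17 | (2E,3R,3aS,5R,6aS)-5-[(1S)-1-bromopropyl]-2-[(3Z)-hex-3-en-5-yn-1-ylidene]hexahydrofuro[3,2-b]furan-3-ol | C#C/C=C\C/C=C1/O[C@H]2C[C@H]([C@@H](Br)CC)O[C@H]2[C@H]1O | intermediate
18 | (2E,3S,3aR,5R,6aS)-3-bromo-5-[(1S)-1-bromopropyl]-2-[(3Z)-hex-3-en-5-yn-1-ylidene]hexahydrofuro[3,2-b]furan | C#C/C=C\C/C=C1/O[C@H]2C[C@H]([C@@H](Br)CC)O[C@H]2[C@@H]1Br | target

**Total step count:** 15. **Longest linear sequence:** 15 steps (the route is fully linear from 1).

**Steps most likely to fail**

1. Step 6 (proposed new method). The hydroxyl may fail to open the oxirane at C9, the lactol may react by other acid-promoted paths (for example migration of the alkynyl group), or the liberated ynone may add a second acetylide. The fallback sets out from 7 and comes back at 9, using known reactions only. LiBH4 (THF, 0 °C) should reduce the lactone to [(2R,3S)-3-[(2R,3S)-3-bromo-2-hydroxypentyl]oxiran-2-yl]methanol F1. Camphorsulfonic acid (cat., CH2Cl2) should then bring about the acid-catalysed epoxy-alcohol cyclisation of the C12 hydroxyl onto C9 (inversion, five-membered ring) to give (2S,3S,5R)-5-[(1S)-1-bromopropyl]-2-(hydroxymethyl)oxolan-3-ol F2. TEMPO/PhI(OAc)2 should oxidise the primary alcohol to (2R,3S,5R)-5-[(1S)-1-bromopropyl]-3-hydroxyoxolane-2-carbaldehyde F3. TMSC≡CLi (THF, −78 °C) should add to give 1-[(2R,3S,5R)-5-[(1S)-1-bromopropyl]-3-hydroxyoxolan-2-yl]-3-(trimethylsilyl)prop-2-yn-1-ol F4 as a mixture of C8 epimers. MnO2 (CH2Cl2) should oxidise only the propargylic hydroxyl and deliver ynone 9.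

2. Step 15. The activated allylic alcohol may ionise, or bromide may attack C6 (SN2′) with shift of the double bond into the ring, or the enol ether may be lost. The fallback sets out from 17 and comes back at 18; it separates activation from displacement. ClCH2SO2Cl and 2,6-lutidine (CH2Cl2, −40 °C) should give (2E,3R,3aR,5R,6aS)-5-[(1S)-1-bromopropyl]-2-[(3Z)-hex-3-en-5-yn-1-ylidene]hexahydrofuro[3,2-b]furan-3-yl chloromethanesulfonate F5. LiBr (THF, 0 °C) should then displace the sulfonate in a direct SN2 step with inversion to give 18.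

3. Step 13. The basic lithium reagent may enolise the β,γ-unsaturated aldehyde (with loss of the enol ether position), or the Z selectivity may erode. The fallback sets out from 15 and comes back at 17, replacing the Peterson step by olefination and coupling. Stork–Zhao olefination (Ph3P=CHI from (iodomethyl)triphenylphosphonium iodide and NaN(SiMe3)2, THF, −78 °C) should give triethyl{[(2E,3R,3aR,5R,6aS)-5-[(1S)-1-bromopropyl]-2-[(3Z)-4-iodobut-3-en-1-ylidene]hexahydrofuro[3,2-b]furan-3-yl]oxy}silane F6. Sonogashira coupling with (trimethylsilyl)acetylene (PdCl2(PPh3)2, CuI, i-Pr2NH, rt) should give triethyl{[(2E,3R,3aR,5R,6aS)-5-[(1S)-1-bromopropyl]-2-[(3Z)-6-(trimethylsilyl)hex-3-en-5-yn-1-ylidene]hexahydrofuro[3,2-b]furan-3-yl]oxy}silane F7. Bu4NF (THF, 0 °C) should remove both silyl groups to give 17.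

**Further compounds**

F1 | step 6 | [(2R,3S)-3-[(2R,3S)-3-bromo-2-hydroxypentyl]oxiran-2-yl]methanol | OC[C@H]1O[C@H]1C[C@H]([C@@H](Br)CC)O
F2 | step 6 | (2S,3S,5R)-5-[(1S)-1-bromopropyl]-2-(hydroxymethyl)oxolan-3-ol | O[C@H]1C[C@H]([C@@H](Br)CC)O[C@H]1CO
F3 | step 6 | (2R,3S,5R)-5-[(1S)-1-bromopropyl]-3-hydroxyoxolane-2-carbaldehyde | O[C@H]1C[C@H]([C@@H](Br)CC)O[C@H]1C=O
F4 | step 6 | 1-[(2R,3S,5R)-5-[(1S)-1-bromopropyl]-3-hydroxyoxolan-2-yl]-3-(trimethylsilyl)prop-2-yn-1-ol (both C1 epimers) | O[C@H]1C[C@H]([C@@H](Br)CC)O[C@H]1C(O)C#C[Si](C)(C)C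
F5 | step 15 | (2E,3R,3aR,5R,6aS)-5-[(1S)-1-bromopropyl]-2-[(3Z)-hex-3-en-5-yn-1-ylidene]hexahydrofuro[3,2-b]furan-3-yl chloromethanesulfonate | C#C/C=C\C/C=C1/O[C@H]2C[C@H]([C@@H](Br)CC)O[C@H]2[C@H]1OS(=O)(=O)CCl
F6 | step 13 | triethyl{[(2E,3R,3aR,5R,6aS)-5-[(1S)-1-bromopropyl]-2-[(3Z)-4-iodobut-3-en-1-ylidene]hexahydrofuro[3,2-b]furan-3-yl]oxy}silane | I/C=C\C/C=C1/O[C@H]2C[C@H]([C@@H](Br)CC)O[C@H]2[C@H]1O[Si](CC)(CC)CC
F7 | step 13 | triethyl{[(2E,3R,3aR,5R,6aS)-5-[(1S)-1-bromopropyl]-2-[(3Z)-6-(trimethylsilyl)hex-3-en-5-yn-1-ylidene]hexahydrofuro[3,2-b]furan-3-yl]oxy}silane | C[Si](C)(C)C#C/C=C\C/C=C1/O[C@H]2C[C@H]([C@@H](Br)CC)O[C@H]2[C@H]1O[Si](CC)(CC)CC
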